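**Retrosynthetic overview**
1. Target 25 ⇐ bis-silyl ether 24 ⇐ acid 22 + epoxy-cyclobutanol 11: palladium-catalysed acylative opening of the four-membered ring makes the CH2–C(=O) bond of the left ketone and releases both ketones at once.
2. 11 ⇐ cyclobutanone 7 by α-prenylation and reagent-controlled epoxidation.
3. 7 ⇐ meso methylenecyclopropane 5 via its oxaspiropentane: enantioselective ring expansion (1,2-alkyl shift) that tells the two cis quaternary carbons apart; 5 ⇐ 1,2-dimethylcyclopentene + CH3CHCl2.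
4. 22 ⇐ o-cresol (ortho-hydroxymethylation, para-oxidation, silylation, bromide) + but-3-yn-1-ol (carboalumination and benzyl coupling fix the E-alkene).
5. Ring order: cyclopentane and arene are bought; cyclopropane (step 1) → cyclobutanone by expansion (step 3) → oxirane (step 5); the four-membered ring is cleaved in step 12.

Assumption: 1,2-dimethylcyclopent-1-ene is bought. Locants in the bicyclic intermediates: C1 and C5 are the bridgeheads, C6 is the carbonyl or carbinol carbon, C7 is the ring CH2. The configuration at C6 of 4, 6, 10 and 11 is inconsequential, because C6 ends up sp2.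

**Route**

Step 1
Reactants: 1 1,2-dimethylcyclopent-1-ene; 2 1,1-dichloroethane
Product: 4 (1R,5S)-6-chloro-1,5,6-trimethylbicyclo[3.1.0]hexane, via 1,1-dichloroethyllithium 3 (not isolated)
Conditions: n-BuLi, Et2O, −35 °C → rt
Reagents that add atoms: none
Why: α-Elimination of the lithium carbenoid and syn [2+1] cyclopropanation of the electron-rich tetrasubstituted alkene (chloromethylcarbene transfer) put both future quaternary carbons cis in a meso cyclopropane.

Step 2
Reactants: 4 (1R,5S)-6-chloro-1,5,6-trimethylbicyclo[3.1.0]hexane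
Product: 5 (1R,5S)-1,5-dimethyl-6-methylidenebicyclo[3.1.0]hexane
Conditions: KOt-Bu, DMSO, 50 °C
Reagents that add atoms: none
Why: E2 dehydrochlorination can only go towards the exocyclic methyl group because both neighbouring ring carbons are quaternary, which is the standard entry to methylenecyclopropanes.

Step 3
Reactants: 5 (1R,5S)-1,5-dimethyl-6-methylidenebicyclo[3.1.0]hexane
Product: 7 (1R,5R)-1,5-dimethylbicyclo[3.2.0]heptan-6-one, via oxaspiropentane 6 (not isolated)
Conditions: DMDO, acetone, −20 °C; evaporate; then chiral BINOL-derived imidodiphosphorimidate Brønsted acid (IDPi, 2 mol%, the enantiomer that gives (1R,5R)-7), PhMe, −60 °C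
Reagents that add atoms: dimethyldioxirane (DMDO), CC1(C)OO1
Why: Proposed new method: the confined chiral acid protonates the oxirane oxygen of meso 6 and its counter-anion decides which of the two enantiotopic cyclopropane bonds (C6–C1 or C6–C5) shifts to the primary oxirane carbon as the C–O bond breaks (cyclopropylcarbinyl-assisted semipinacol 1,2-shift), so one ring expansion sets both quaternary centres as (1R,5R) with the cis relationship already fixed by the cyclopropane, the closest known reactions being the LiI- or acid-promoted oxaspiropentane-to-cyclobutanone rearrangement and chiral-Brønsted-acid-catalysed enantioselective semipinacol and Meinwald rearrangements.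

Step 4
Reactants: 7 (1R,5R)-1,5-dimethylbicyclo[3.2.0]heptan-6-one; 8 1-chloro-3-methylbut-2-ene
Product: 10 (1R,5R,6S)-1,5-dimethyl-6-(3-methylbut-2-en-1-yl)bicyclo[3.2.0]heptan-6-ol, via prenylbarium chloride 9 (not isolated)
Conditions: activated Ba metal (from BaI2 and 2 equiv lithium biphenylide, LiC12H10, THF, rt), 8, −78 °C; then 7, −78 °C; aq. NH4Cl
Reagents that add atoms: none
Why: Allylic barium reagents add to ketones at the unsubstituted α-terminus (Yamamoto allylbarium addition), here mainly from the convex face of the strained, electrophilic cyclobutanone.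

Step 5
Reactants: 10 (1R,5R,6S)-1,5-dimethyl-6-(3-methylbut-2-en-1-yl)bicyclo[3.2.0]heptan-6-ol
Product: 11 (1R,5R,6R)-6-{[(2S)-3,3-dimethyloxiran-2-yl]methyl}-1,5-dimethylbicyclo[3.2.0]heptan-6-ol
Conditions: ent-Shi ketone (L-fructose-derived, 0.3 equiv), KHSO5 (as Oxone, 2KHSO5·KHSO4·K2SO4), K2CO3, Bu4NHSO4, MeCN–(MeO)2CH2–aq. Na2B4O7 buffer (pH 10.5), 0 °C
Reagents that add atoms: potassium peroxymonosulfate (KHSO5), [K+].[O-]S(=O)(=O)OO
Why: Shi asymmetric epoxidation of the only alkene, a trisubstituted prenyl group, is reagent-controlled through the spiro dioxirane transition state, and the ketone enantiomeric to the D-fructose-derived one delivers the (S)-oxirane.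

Step 6
Reactants: 12 2-methylphenol
Product: 14 2-(hydroxymethyl)-6-methylphenol, via benzodioxaborin 13 (not isolated)
Conditions: PhB(OH)2, (CH2O)n, EtCO2H (cat.), PhMe, reflux (−H2O); then 30% H2O2, THF, 0 °C
Reagents that add atoms: paraformaldehyde (formaldehyde), C=O
Why: Nagata ortho-hydroxymethylation, in which the aryl phenylboronate delivers formaldehyde intramolecularly to the only free ortho position and oxidative cleavage of the benzodioxaborin frees the salicyl alcohol.

Step 7
Reactants: 14 2-(hydroxymethyl)-6-methylphenol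
Product: 16 2-(hydroxymethyl)-6-methylbenzene-1,4-diol, via quinone 15 (not isolated)
Conditions: Co(salen) (C16H14CoN2O2, 10 mol%), O2 (1 atm), DMF, rt; then aq. Na2S2O4, EtOAc
Reagents that add atoms: dioxygen, O=O
Why: Cobalt–salen-catalysed aerobic oxidation of a 2,6-disubstituted phenol gives the para-quinone at the only open position, and dithionite reduction delivers the hydroquinone.

Step 8
Reactants: 16 2-(hydroxymethyl)-6-methylbenzene-1,4-diol
Product: 17 tert-butyl{[2,5-bis(tert-butyldimethylsilyloxy)-3-methylphenyl]methoxy}dimethylsilane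
Conditions: TBSCl (3.5 equiv), imidazole, DMF, rt
Reagents that add atoms: tert-butyldimethylsilyl chloride (TBSCl), CC(C)(C)[Si](C)(C)Cl
Why: Imidazole-mediated silyl transfer protects both phenols and the benzylic alcohol in one standard silylation.

Step 9
Reactants: 17 tert-butyl{[2,5-bis(tert-butyldimethylsilyloxy)-3-methylphenyl]methoxy}dimethylsilane
Product: 18 1-(bromomethyl)-2,5-bis(tert-butyldimethylsilyloxy)-3-methylbenzene
Conditions: Ph3PBr2, CH2Cl2, 0 °C → rt
Reagents that add atoms: dibromotriphenylphosphorane (Ph3PBr2), BrP(Br)(c1ccccc1)(c1ccccc1)c1ccccc1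
Why: Ph3PBr2 converts benzylic silyl ethers directly into bromides by SN2 displacement on the oxyphosphonium intermediate, whereas aryl silyl ethers cannot be displaced.

Step 10
Reactants: 19 but-3-yn-1-ol; 18 1-(bromomethyl)-2,5-bis(tert-butyldimethylsilyloxy)-3-methylbenzene
Product: 21 (E)-5-[2,5-bis(tert-butyldimethylsilyloxy)-3-methylphenyl]-3-methylpent-3-en-1-ol, via alkenylalane 20 (not isolated)
Conditions: 19, AlMe3 (3 equiv), Cp2ZrCl2 (0.25 equiv), ClCH2CH2Cl, 0 °C → rt; then 18, Pd(PPh3)4 (5 mol%), THF, rt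
Reagents that add atoms: trimethylaluminium (AlMe3), C[Al](C)C
Why: Negishi zirconium-catalysed syn-carboalumination puts methyl on the internal alkyne carbon cis to aluminium, and palladium-catalysed alkenyl–benzyl cross-coupling with retention fixes the E trisubstituted alkene.

Step 11
Reactants: 21 (E)-5-[2,5-bis(tert-butyldimethylsilyloxy)-3-methylphenyl]-3-methylpent-3-en-1-ol
Product: 22 (E)-5-[2,5-bis(tert-butyldimethylsilyloxy)-3-methylphenyl]-3-methylpent-3-enoic acid
Conditions: TEMPO (10 mol%), NaClO2, NaOCl (5 mol%), pH 6.7 phosphate buffer, MeCN, 35 °C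
Reagents that add atoms: sodium chlorite (NaClO2), [Na+].[O-]Cl=O
Why: The TEMPO/NaClO2 oxidation (Zhao variant of the Anelli oxidation) takes the primary alcohol to the acid under buffered conditions that neither move the β,γ-alkene into conjugation nor cleave the aryl silyl ethers.

Step 12
Reactants: 22 (E)-5-[2,5-bis(tert-butyldimethylsilyloxy)-3-methylphenyl]-3-methylpent-3-enoic acid; 11 (1R,5R,6R)-6-{[(2S)-3,3-dimethyloxiran-2-yl]methyl}-1,5-dimethylbicyclo[3.2.0]heptan-6-ol
Product: 24 (E)-6-[2,5-bis(tert-butyldimethylsilyloxy)-3-methylphenyl]-1-[(1R,2R)-2-{2-[(2S)-3,3-dimethyloxiran-2-yl]acetyl}-1,2-dimethylcyclopentyl]-4-methylhex-4-en-2-one, via acid chloride 23 (not isolated)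
Conditions: 22, Me2C=C(Cl)NMe2, CH2Cl2, 0 °C; then 11, Pd2(dba)3 [tris(dibenzylideneacetone)dipalladium] (2.5 mol%), XPhos (6 mol%), K3PO4, PhMe, CO (1 atm), 40 °C
Reagents that add atoms: none
Why: Proposed new method: oxidative addition of acid chloride 23 to zerovalent palladium gives an acylpalladium chloride that exchanges chloride for the tertiary cyclobutanolate of 11, strain-driven β-carbon elimination then cleaves the less hindered C6–C7 bond to a neopentyl-type alkylpalladium that has no β-hydrogen, and acyl–alkyl reductive elimination forms the CH2–C(=O) bond of the left ketone while C6 becomes the right ketone and neither quaternary centre is touched (CO only holds back decarbonylation of the β,γ-unsaturated acyl group), the closest known reactions being the palladium-catalysed ring-opening arylation of tert-cyclobutanols with aryl bromides and the palladium-catalysed acylation of cyclopropanols with acid chlorides to 1,4-diketones.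

Step 13
Reactants: 24 (E)-6-[2,5-bis(tert-butyldimethylsilyloxy)-3-methylphenyl]-1-[(1R,2R)-2-{2-[(2S)-3,3-dimethyloxiran-2-yl]acetyl}-1,2-dimethylcyclopentyl]-4-methylhex-4-en-2-one
Product: 25 (E)-6-(2,5-dihydroxy-3-methylphenyl)-1-[(1R,2R)-2-{2-[(2S)-3,3-dimethyloxiran-2-yl]acetyl}-1,2-dimethylcyclopentyl]-4-methylhex-4-en-2-one
Conditions: Bu4NF, AcOH (1:1), THF, 0 °C, Ar
Reagents that add atoms: none
Why: Acetic-acid-buffered fluoride desilylation cleaves the two aryl silyl ethers without base-induced β-elimination of the β,γ-epoxy ketone or conjugation of the β,γ-enone.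

**Compound list**
1 | 1,2-dimethylcyclopent-1-ene | CC1=C(C)CCC1 | starting material
2 | 1,1-dichloroethane | CC(Cl)Cl | starting material
3 | 1,1-dichloroethyllithium | [Li]C(C)(Cl)Cl | intermediate
4 | (1R,5S)-6-chloro-1,5,6-trimethylbicyclo[3.1.0]hexane (meso, C6 epimers) | C[C@]12CCC[C@@]1(C)C2(C)Cl | intermediate
5 | (1R,5S)-1,5-dimethyl-6-methylidenebicyclo[3.1.0]hexane (meso) | C[C@]12CCC[C@@]1(C)C2=C | intermediate
6 | (1R,5S)-1,5-dimethylspiro[bicyclo[3.1.0]hexane-6,2'-oxirane] (meso oxaspiropentane) | C[C@]12CCC[C@@]1(C)C21CO1 | intermediate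
7 | (1R,5R)-1,5-dimethylbicyclo[3.2.0]heptan-6-one | O=C1C[C@@]2(C)CCC[C@@]12C | intermediate
8 | 1-chloro-3-methylbut-2-ene (prenyl chloride) | CC(C)=CCCl | starting material
9 | prenylbarium chloride (C5H9BaCl) | CC(C)=CC[Ba]Cl | intermediate
10 | (1R,5R,6S)-1,5-dimethyl-6-(3-methylbut-2-en-1-yl)bicyclo[3.2.0]heptan-6-ol (prenyl on the face of the bridgehead methyls) | O[C@@]1(CC=C(C)C)C[C@@]2(C)CCC[C@@]12C | intermediate
11 | (1R,5R,6R)-6-{[(2S)-3,3-dimethyloxiran-2-yl]methyl}-1,5-dimethylbicyclo[3.2.0]heptan-6-ol (same arrangement at C6 as in 10; the descriptor changes by priority) | O[C@@]1(C[C@@H]2OC2(C)C)C[C@@]3(C)CCC[C@@]13C | intermediate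
12 | 2-methylphenol (o-cresol) | Cc1ccccc1O | starting material
13 | 8-methyl-2-phenyl-4H-1,3,2-benzodioxaborinine | Cc1cccc2COB(Oc12)c1ccccc1 | intermediate
14 | 2-(hydroxymethyl)-6-methylphenol | Cc1cccc(CO)c1O | intermediate
15 | 2-(hydroxymethyl)-6-methylcyclohexa-2,5-diene-1,4-dione | CC1=CC(=O)C=C(CO)C1=O | intermediate
16 | 2-(hydroxymethyl)-6-methylbenzene-1,4-diol | Cc1cc(O)cc(CO)c1O | intermediate
17 | tert-butyl{[2,5-bis(tert-butyldimethylsilyloxy)-3-methylphenyl]methoxy}dimethylsilane | Cc1cc(O[Si](C)(C)C(C)(C)C)cc(CO[Si](C)(C)C(C)(C)C)c1O[Si](C)(C)C(C)(C)C | intermediate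
18 | 1-(bromomethyl)-2,5-bis(tert-butyldimethylsilyloxy)-3-methylbenzene | Cc1cc(O[Si](C)(C)C(C)(C)C)cc(CBr)c1O[Si](C)(C)C(C)(C)C | intermediate
19 | but-3-yn-1-ol | C#CCCO | starting material
20 | dimethyl[(1E)-4-(dimethylalumanyloxy)-2-methylbut-1-en-1-yl]alumane | C/C(=C\[Al](C)C)CCO[Al](C)C | intermediate
21 | (E)-5-[2,5-bis(tert-butyldimethylsilyloxy)-3-methylphenyl]-3-methylpent-3-en-1-ol | C/C(=C\Cc1cc(O[Si](C)(C)C(C)(C)C)cc(C)c1O[Si](C)(C)C(C)(C)C)CCO | intermediate
22 | (E)-5-[2,5-bis(tert-butyldimethylsilyloxy)-3-methylphenyl]-3-methylpent-3-enoic acid | C/C(=C\Cc1cc(O[Si](C)(C)C(C)(C)C)cc(C)c1O[Si](C)(C)C(C)(C)C)CC(=O)O | intermediate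
23 | (E)-5-[2,5-bis(tert-butyldimethylsilyloxy)-3-methylphenyl]-3-methylpent-3-enoyl chloride | C/C(=C\Cc1cc(O[Si](C)(C)C(C)(C)C)cc(C)c1O[Si](C)(C)C(C)(C)C)CC(Cl)=O | intermediate
24 | (E)-6-[2,5-bis(tert-butyldimethylsilyloxy)-3-methylphenyl]-1-[(1R,2R)-2-{2-[(2S)-3,3-dimethyloxiran-2-yl]acetyl}-1,2-dimethylcyclopentyl]-4-methylhex-4-en-2-one | C/C(=C\Cc1cc(O[Si](C)(C)C(C)(C)C)cc(C)c1O[Si](C)(C)C(C)(C)C)CC(=O)C[C@@]1(C)CCC[C@@]1(C)C(=O)C[C@@H]1OC1(C)C | intermediate
25 | (E)-6-(2,5-dihydroxy-3-methylphenyl)-1-[(1R,2R)-2-{2-[(2S)-3,3-dimethyloxiran-2-yl]acetyl}-1,2-dimethylcyclopentyl]-4-methylhex-4-en-2-one | C/C(=C\Cc1cc(O)cc(C)c1O)CC(=O)C[C@@]1(C)CCC[C@@]1(C)C(=O)C[C@@H]1OC1(C)C | target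

**Totals**
Total step count: 13. Longest linear sequence: 8 steps (12 → 14 → 16 → 17 → 18 → 21 → 22 → 24 → 25). The other arm is 7 steps (1 → 4 → 5 → 7 → 10 → 11 → 24 → 25).

**Three steps most likely to fail**

Step 3 (proposed new enantioselective ring expansion). The rearrangement itself is safe, but the enantiotopic-bond selection may be low, and the two meso epimers of 6 may behave differently. The fallback uses known chemistry and replaces catalysis by resolution. It sets out from 5: DMDO epoxidation to 6 and rearrangement with catalytic LiI in CH2Cl2 give racemic 1,5-dimethylbicyclo[3.2.0]heptan-6-one F1. Lithiated (S)-N,S-dimethyl-S-phenylsulfoximine (n-BuLi, THF, −78 °C) adds to F1 to give two β-hydroxysulfoximines, the (1R,5R,6S) adduct F2 and the (1S,5S,6R) adduct F3 (Johnson ketone resolution). These are separated on silica, and thermolysis of F2 (PhMe, 110 °C) releases the ketone, coming back to the route at 7.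

Step 4 (α-selective prenylation with activated barium). The risks are γ-attack giving the reverse-prenyl carbinol and the handling of the activated metal. The fallback builds the prenyl group in two stages and sets out from 7. Allylmagnesium bromide (THF, −78 °C) gives (1R,5R,6S)-1,5-dimethyl-6-(prop-2-en-1-yl)bicyclo[3.2.0]heptan-6-ol F4. Cross-metathesis of F4 with excess 2-methylbut-2-ene (second-generation Grubbs catalyst, (H2IMes)(PCy3)Cl2Ru=CHPh, 5 mol%, 40 °C) turns allyl into prenyl and comes back to the route at 10.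

Step 12 (proposed new acylative ring opening). The risks are decarbonylation of the β,γ-unsaturated acylpalladium to an allyl complex, O-acylation of the carbinol, cleavage of the C6–C5 instead of the C6–C7 bond, and base-induced opening of the epoxy ketone. The fallback uses known chemistry and replaces the metal-mediated C–C cleavage by an aldol / retro-aldol (de Mayo-type) sequence. It sets out from 7 and 21.
- Dess–Martin oxidation of 21 gives (E)-5-[2,5-bis(tert-butyldimethylsilyloxy)-3-methylphenyl]-3-methylpent-3-enal F5.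
- The dibutylboron enolate of 7 (Bu2BOTf, i-Pr2NEt, CH2Cl2, −78 °C) adds to F5 to give the C7 aldol, (1R,5R)-7-{(E)-5-[2,5-bis(tert-butyldimethylsilyloxy)-3-methylphenyl]-1-hydroxy-3-methylpent-3-en-1-yl}-1,5-dimethylbicyclo[3.2.0]heptan-6-one F6.
- Excess prenylbarium chloride 9 adds to the ring ketone to give the diol, (1R,5R)-7-{(E)-5-[2,5-bis(tert-butyldimethylsilyloxy)-3-methylphenyl]-1-hydroxy-3-methylpent-3-en-1-yl}-1,5-dimethyl-6-(3-methylbut-2-en-1-yl)bicyclo[3.2.0]heptan-6-ol F7.
- Dess–Martin oxidation of the secondary alcohol gives the β-hydroxy ketone, (E)-5-[2,5-bis(tert-butyldimethylsilyloxy)-3-methylphenyl]-1-[(1R,5R)-6-hydroxy-1,5-dimethyl-6-(3-methylbut-2-en-1-yl)bicyclo[3.2.0]heptan-7-yl]-3-methylpent-3-en-1-one F8.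
- Hydroxyl-directed epoxidation of the homoallylic prenyl alkene (t-BuOOH, VO(Oi-Pr)3, chiral bishydroxamic acid ligand) leaves the remote chain alkene alone and gives (E)-5-[2,5-bis(tert-butyldimethylsilyloxy)-3-methylphenyl]-1-[(1R,5R)-6-{[(2S)-3,3-dimethyloxiran-2-yl]methyl}-6-hydroxy-1,5-dimethylbicyclo[3.2.0]heptan-7-yl]-3-methylpent-3-en-1-one F9. Epoxide stereocontrol is the weak point of this sequence.
- Strain-driven retro-aldol cleavage of the C6–C7 bond of F9 (DBU cat., CH2Cl2, 0 °C) comes back to the route at 24.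

Further compounds
F1 | step 3 | racemic 1,5-dimethylbicyclo[3.2.0]heptan-6-one | CC12CCCC1(C)C(=O)C2
F2 | step 3 | (1R,5R,6S)-1,5-dimethyl-6-{[(S)-N-methyl-S-phenylsulfonimidoyl]methyl}bicyclo[3.2.0]heptan-6-ol | CN=[S@](=O)(C[C@]1(O)C[C@@]2(C)CCC[C@@]12C)c1ccccc1
F3 | step 3 | (1S,5S,6R)-1,5-dimethyl-6-{[(S)-N-methyl-S-phenylsulfonimidoyl]methyl}bicyclo[3.2.0]heptan-6-ol | CN=[S@](=O)(C[C@@]1(O)C[C@]2(C)CCC[C@]12C)c1ccccc1
F4 | step 4 | (1R,5R,6S)-1,5-dimethyl-6-(prop-2-en-1-yl)bicyclo[3.2.0]heptan-6-ol | O[C@@]1(CC=C)C[C@@]2(C)CCC[C@@]12C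
F5 | step 12 | (E)-5-[2,5-bis(tert-butyldimethylsilyloxy)-3-methylphenyl]-3-methylpent-3-enal | C/C(=C\Cc1cc(O[Si](C)(C)C(C)(C)C)cc(C)c1O[Si](C)(C)C(C)(C)C)CC=O
F6 | step 12 | (1R,5R)-7-{(E)-5-[2,5-bis(tert-butyldimethylsilyloxy)-3-methylphenyl]-1-hydroxy-3-methylpent-3-en-1-yl}-1,5-dimethylbicyclo[3.2.0]heptan-6-one (epimers at C7 and the carbinol) | C/C(=C\Cc1cc(O[Si](C)(C)C(C)(C)C)cc(C)c1O[Si](C)(C)C(C)(C)C)CC(O)C1C(=O)[C@]2(C)CCC[C@]12C
F7 | step 12 | (1R,5R)-7-{(E)-5-[2,5-bis(tert-butyldimethylsilyloxy)-3-methylphenyl]-1-hydroxy-3-methylpent-3-en-1-yl}-1,5-dimethyl-6-(3-methylbut-2-en-1-yl)bicyclo[3.2.0]heptan-6-ol | C/C(=C\Cc1cc(O[Si](C)(C)C(C)(C)C)cc(C)c1O[Si](C)(C)C(C)(C)C)CC(O)C1C(O)(CC=C(C)C)[C@]2(C)CCC[C@]12C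
F8 | step 12 | (E)-5-[2,5-bis(tert-butyldimethylsilyloxy)-3-methylphenyl]-1-[(1R,5R)-6-hydroxy-1,5-dimethyl-6-(3-methylbut-2-en-1-yl)bicyclo[3.2.0]heptan-7-yl]-3-methylpent-3-en-1-one | C/C(=C\Cc1cc(O[Si](C)(C)C(C)(C)C)cc(C)c1O[Si](C)(C)C(C)(C)C)CC(=O)C1C(O)(CC=C(C)C)[C@]2(C)CCC[C@]12C
F9 | step 12 | (E)-5-[2,5-bis(tert-butyldimethylsilyloxy)-3-methylphenyl]-1-[(1R,5R)-6-{[(2S)-3,3-dimethyloxiran-2-yl]methyl}-6-hydroxy-1,5-dimethylbicyclo[3.2.0]heptan-7-yl]-3-methylpent-3-en-1-one | C/C(=C\Cc1cc(O[Si](C)(C)C(C)(C)C)cc(C)c1O[Si](C)(C)C(C)(C)C)CC(=O)C1C(O)(C[C@@H]3OC3(C)C)[C@]2(C)CCC[C@]12C
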